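**Retrosynthetic overview**

1. The strategy rests on the 1,5-relationship between the tertiary carbinol C8 and the benzylic ether carbon C7 through C8'–C9'–O2: a C8 ketone in ring A can take a hydrogen from C7 and bond to it across what becomes ring B (lignan numbering: C7/C7' benzylic, C8 carbinol, C8' ring-fusion CH, C9/C9' the OCH2 carbons, O1 in ring A joining C7' and C9, O2 in ring B joining C7 and C9').
2. Target 18 ⇐ bis-silyl ether 17 (desilylation) ⇐ ring-A ketone 16 by Norrish–Yang photocyclisation (C7–C8 bond, ring B, stereocentres C7 and C8).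
3. 16 ⇐ chloromethyl ketone 15 by O1–C9 etherification (ring A) ⇐ Weinreb amide 14 ⇐ anti-aldol adduct 13 (C7'–C8' bond, both stereocentres from an oxazolidinone auxiliary).
4. 13 ⇐ aldehyde 3 + imide 11; 11 ⇐ acid 8 ⇐ oxa-Michael addition of benzylic alcohol 4 to methyl acrylate; 3 and 4 ⇐ syringaldehyde.
5. Ring order: ring A (step 9), then ring B (step 10).

Key step: step 10

Abbreviations: Ar = 4-(tert-butyldimethylsilyloxy)-3,5-dimethoxyphenyl; TBS = tert-butyldimethylsilyl. Aldehyde 3 is divided between steps 2 and 6.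
Remark: the MgCl2-catalysed aldol of the (S)-4-benzyloxazolidinone imide is assumed to follow its usual sense (chelated Z-enolate, attack anti to the benzyl group), which gives the (2R,3S) anti adduct needed here.

**Step 1**
Reactants: 1 syringaldehyde; 2 tert-butyldimethylsilyl chloride
Product: 3 4-(tert-butyldimethylsilyloxy)-3,5-dimethoxybenzaldehyde
Conditions: imidazole, DMF, rt
Reagents that add atoms: none
Why: Imidazole-promoted O-silylation of the acidic phenol (silyl ether protection) should be clean and masks the O–H group that would otherwise quench the enolate, carbenoid and excited-ketone chemistry that follows.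

**Step 2**
Reactants: 3 4-(tert-butyldimethylsilyloxy)-3,5-dimethoxybenzaldehyde
Product: 4 (Ar)methanol
Conditions: NaBH4, MeOH/THF, 0 °C
Reagents that add atoms: none
Why: Hydride reduction of the aryl aldehyde with NaBH4 is fast at 0 °C, where the hindered aryl silyl ether should be retained.

**Step 3**
Reactants: 4 (Ar)methanol; 5 methyl acrylate
Product: 6 methyl 3-[(Ar)methoxy]propanoate
Conditions: NaH (0.1 equiv), methyl acrylate (3 equiv), THF, 0 °C
Reagents that add atoms: none
Why: Base-catalysed oxa-Michael addition, in which the catalytic benzylic alkoxide adds to the acrylate and the ester enolate is reprotonated by more alcohol, should build the C7–O2–C9' ether while the aryl silyl ether meets only a trace of alkoxide at low temperature.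

**Step 4**
Reactants: 6 methyl 3-[(Ar)methoxy]propanoate
Product: 8 3-[(Ar)methoxy]propanoic acid, via trimethylstannyl ester 7 (not isolated)
Conditions: Me3SnOH, 1,2-dichloroethane, 70 °C; then 5% aq. HCl
Reagents that add atoms: trimethyltin hydroxide, C[Sn](C)(C)O
Why: Trimethyltin hydroxide ester hydrolysis through the tin carboxylate is a near-neutral cleavage of methyl esters, chosen so that neither retro-oxa-Michael loss of the benzylic alkoxide nor hydroxide attack on the aryl silyl ether intervenes.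

**Step 5**
Reactants: 8 3-[(Ar)methoxy]propanoic acid; 9 (S)-4-benzyloxazolidin-2-one
Product: 11 (S)-4-benzyl-3-{3-[(Ar)methoxy]propanoyl}oxazolidin-2-one, via mixed pivalic anhydride 10 (not isolated)
Conditions: PivCl, Et3N, THF, −20 °C; then LiCl, 9, −20 °C to rt
Reagents that add atoms: none
Why: N-Acylation of the oxazolidinone through the mixed pivalic anhydride with LiCl/Et3N activation needs no strong base, and the hindered pivaloyl carbonyl directs attack to the desired acyl group.

**Step 6**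
Reactants: 11 (S)-4-benzyl-3-{3-[(Ar)methoxy]propanoyl}oxazolidin-2-one; 3 4-(tert-butyldimethylsilyloxy)-3,5-dimethoxybenzaldehyde
Product: 13 (S)-4-benzyl-3-[(2R,3S)-3-Ar-3-hydroxy-2-{[(Ar)methoxy]methyl}propanoyl]oxazolidin-2-one, via trimethylsilyl ether 12 (not isolated)
Conditions: 3 (1.2 equiv), MgCl2 (0.2 equiv), NaSbF6 (0.3 equiv), Et3N, TMSCl, EtOAc, rt; then TFA (cat.), MeOH, 0 °C
Reagents that add atoms: none
Why: In this MgCl2-catalysed direct anti-aldol of an N-acyloxazolidinone, soft enolisation gives the magnesium-chelated Z-enolate, the non-enolisable aryl aldehyde adds to the face opposite the benzyl group through a boat-like transition state so that C8' (R) and C7' (S) are set anti, silylation of the aldolate by TMSCl turns the catalyst over, and methanolysis then frees the hydroxyl.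

**Step 7**
Reactants: 13 (S)-4-benzyl-3-[(2R,3S)-3-Ar-3-hydroxy-2-{[(Ar)methoxy]methyl}propanoyl]oxazolidin-2-one
Product: 14 (2R,3S)-3-Ar-3-hydroxy-N-methoxy-N-methyl-2-{[(Ar)methoxy]methyl}propanamide
Conditions: MeNHOMe·HCl, Me3Al, CH2Cl2, −15 to 0 °C; then 0.5 M HCl, 0 °C
Reagents that add atoms: N,O-dimethylhydroxylamine hydrochloride, CNOC.Cl
Why: Aluminium amide transamination of the β-hydroxy imide (Weinreb amide formation), in which the aluminium alkoxide of the free C7' hydroxyl directs attack to the exocyclic carbonyl, should release the auxiliary without epimerising C8'.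

**Step 8**
Reactants: 14 (2R,3S)-3-Ar-3-hydroxy-N-methoxy-N-methyl-2-{[(Ar)methoxy]methyl}propanamide
Product: 15 (3R,4S)-4-Ar-1-chloro-4-hydroxy-3-{[(Ar)methoxy]methyl}butan-2-one
Conditions: ICH2Cl, MeLi·LiBr, THF, −78 °C; then aq. NH4Cl, −78 °C
Reagents that add atoms: chloroiodomethane, ClCI
Why: In this Weinreb ketone synthesis with the carbenoid chloromethyllithium generated in the flask at −78 °C, one equivalent is spent on the hydroxyl, the chelated tetrahedral adduct prevents over-addition, and the cold quench should leave C8' and the β-alkoxy arm untouched.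

**Step 9**
Reactants: 15 (3R,4S)-4-Ar-1-chloro-4-hydroxy-3-{[(Ar)methoxy]methyl}butan-2-one
Product: 16 (4R,5S)-5-Ar-4-{[(Ar)methoxy]methyl}oxolan-3-one
Conditions: K2CO3, NaI (0.1 equiv), acetone, 0 °C to rt
Reagents that add atoms: none
Why: Intramolecular Williamson etherification (5-exo-tet SN2 at the strongly activated α-halo ketone carbon) forms O1–C9 and closes ring A, the carbonate-generated C7' alkoxide being far more nucleophilic than the neighbouring ether oxygen O2, and the anti C7'/C8' relationship becomes the trans arrangement of ring A, which is also the stable one beside the ketone.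

**Step 10**
Reactants: 16 (4R,5S)-5-Ar-4-{[(Ar)methoxy]methyl}oxolan-3-one
Product: 17 (1S,2R,5R,6S)-2,6-di-Ar-3,7-dioxabicyclo[3.3.0]octan-1-ol
Conditions: hν (medium-pressure mercury lamp, Pyrex filter), degassed benzene (0.01 M), rt
Reagents that add atoms: none
Why: n,π* excitation of the C8 ketone is followed by 1,6-hydrogen transfer from the benzylic ether CH2 (the future C7) to the carbonyl oxygen through a seven-membered transition state, and the resulting 1,5-biradical (C8 ketyl, C7 radical stabilised by O2 and the arene) recombines to form C7–C8; this is the Norrish–Yang photocyclisation in its δ-hydrogen variant, known for β-alkoxy ketones, which give 3-hydroxytetrahydrofurans. Ring B is closed as a five-membered ring by radical–radical coupling between C8 and C7. At C8 the control element is the C8' centre, because the short C8'–C9'–O2 tether allows bonding only on the face of ring A that carries the arm, so the fusion must be cis and the hydroxyl lies on the convex face, cis to H8'. At C7 the configuration is decided in the closure of the biradical, where the aryl group should take the exo position on the convex face and avoid the C9 methylene and O1 of ring A; the C7 epimer is the expected minor product and should be separable. The step needs site selectivity in the hydrogen transfer and the substrate secures it, since the C7 hydrogens are activated twice (α-oxygen and benzylic) and are the only activated hydrogens within reach of the carbonyl oxygen (C7'–H is held in ring A and the C9' hydrogens would need a five-membered transition state). Silylation removes the phenolic O–H donors, and the trans C7'/C8' arrangement is carried into the product unchanged.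

**Step 11**
Reactants: 17 (1S,2R,5R,6S)-2,6-di-Ar-3,7-dioxabicyclo[3.3.0]octan-1-ol
Product: 18 8-hydroxysyringaresinol
Conditions: TBAF, AcOH, THF, 0 °C
Reagents that add atoms: none
Why: Fluoride-induced cleavage of both aryl silyl ethers (driven by Si–F bond formation), buffered with acetic acid so that the phenoxides are protonated at once, should leave the benzylic ethers, the tertiary alcohol and all four stereocentres untouched.

**Compound list**

1 | syringaldehyde (4-hydroxy-3,5-dimethoxybenzaldehyde) | COc1cc(C=O)cc(OC)c1O | starting material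
2 | tert-butyldimethylsilyl chloride | CC(C)(C)[Si](C)(C)Cl | starting material
3 | 4-(tert-butyldimethylsilyloxy)-3,5-dimethoxybenzaldehyde | COc1cc(C=O)cc(OC)c1O[Si](C)(C)C(C)(C)C | intermediate
4 | [4-(tert-butyldimethylsilyloxy)-3,5-dimethoxyphenyl]methanol | COc1cc(CO)cc(OC)c1O[Si](C)(C)C(C)(C)C | intermediate
5 | methyl acrylate | C=CC(=O)OC | starting material
6 | methyl 3-[(Ar)methoxy]propanoate | COC(=O)CCOCc1cc(OC)c(O[Si](C)(C)C(C)(C)C)c(OC)c1 | intermediate
7 | trimethylstannyl 3-[(Ar)methoxy]propanoate | C[Sn](C)(C)OC(=O)CCOCc1cc(OC)c(O[Si](C)(C)C(C)(C)C)c(OC)c1 | intermediate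
8 | 3-[(Ar)methoxy]propanoic acid | OC(=O)CCOCc1cc(OC)c(O[Si](C)(C)C(C)(C)C)c(OC)c1 | intermediate
9 | (S)-4-benzyloxazolidin-2-one | O=C1N[C@@H](Cc2ccccc2)CO1 | starting material
10 | 3-[(Ar)methoxy]propanoic pivalic anhydride | CC(C)(C)C(=O)OC(=O)CCOCc1cc(OC)c(O[Si](C)(C)C(C)(C)C)c(OC)c1 | intermediate
11 | (S)-4-benzyl-3-{3-[(Ar)methoxy]propanoyl}oxazolidin-2-one | O=C(CCOCc1cc(OC)c(O[Si](C)(C)C(C)(C)C)c(OC)c1)N1[C@@H](Cc2ccccc2)COC1=O | intermediate
12 | (S)-4-benzyl-3-[(2R,3S)-3-Ar-2-{[(Ar)methoxy]methyl}-3-(trimethylsilyloxy)propanoyl]oxazolidin-2-one | O=C([C@H](COCc1cc(OC)c(O[Si](C)(C)C(C)(C)C)c(OC)c1)[C@H](O[Si](C)(C)C)c1cc(OC)c(O[Si](C)(C)C(C)(C)C)c(OC)c1)N1[C@@H](Cc2ccccc2)COC1=O | intermediate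
13 | (S)-4-benzyl-3-[(2R,3S)-3-Ar-3-hydroxy-2-{[(Ar)methoxy]methyl}propanoyl]oxazolidin-2-one | O=C([C@H](COCc1cc(OC)c(O[Si](C)(C)C(C)(C)C)c(OC)c1)[C@H](O)c1cc(OC)c(O[Si](C)(C)C(C)(C)C)c(OC)c1)N1[C@@H](Cc2ccccc2)COC1=O | intermediate
14 | (2R,3S)-3-Ar-3-hydroxy-N-methoxy-N-methyl-2-{[(Ar)methoxy]methyl}propanamide | CON(C)C(=O)[C@H](COCc1cc(OC)c(O[Si](C)(C)C(C)(C)C)c(OC)c1)[C@H](O)c1cc(OC)c(O[Si](C)(C)C(C)(C)C)c(OC)c1 | intermediate
15 | (3R,4S)-4-Ar-1-chloro-4-hydroxy-3-{[(Ar)methoxy]methyl}butan-2-one | ClCC(=O)[C@H](COCc1cc(OC)c(O[Si](C)(C)C(C)(C)C)c(OC)c1)[C@H](O)c1cc(OC)c(O[Si](C)(C)C(C)(C)C)c(OC)c1 | intermediate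
16 | (4R,5S)-5-Ar-4-{[(Ar)methoxy]methyl}oxolan-3-one (trans; photocyclisation precursor) | COc1cc([C@H]2OCC(=O)[C@@H]2COCc2cc(OC)c(O[Si](C)(C)C(C)(C)C)c(OC)c2)cc(OC)c1O[Si](C)(C)C(C)(C)C | intermediate
17 | (1S,2R,5R,6S)-2,6-di-Ar-3,7-dioxabicyclo[3.3.0]octan-1-ol (bis-TBS ether of 8-hydroxysyringaresinol) | COc1cc([C@H]2OC[C@]3(O)[C@@H](c4cc(OC)c(O[Si](C)(C)C(C)(C)C)c(OC)c4)OC[C@H]23)cc(OC)c1O[Si](C)(C)C(C)(C)C | intermediate
18 | 8-hydroxysyringaresinol, (1S,2R,5R,6S)-2,6-bis(4-hydroxy-3,5-dimethoxyphenyl)-3,7-dioxabicyclo[3.3.0]octan-1-ol, (7R,7'S,8S,8'R) in lignan numbering | COc1cc([C@H]2OC[C@]3(O)[C@@H](c4cc(OC)c(O)c(OC)c4)OC[C@H]23)cc(OC)c1O | target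

**Step count and risks**

Total step count: 11. Longest linear sequence: 11 steps (1 → 3 → 4 → 6 → 8 → 11 → 13 → 14 → 15 → 16 → 17 → 18); the auxiliary 9 and part of aldehyde 3 enter as side inputs.

The three steps most likely to fail:

Step 10 (photocyclisation). The excited ketone may be deactivated by charge transfer from the electron-rich aryl group that sits β to the carbonyl, or may lose material by α-cleavage before hydrogen transfer, and the biradical may close with poor facial preference at C7. The fallback sets out from 16 and comes back at 18; it makes the arenes poorer donors before irradiation. Buffered TBAF/AcOH should give the diphenol ketone (4R,5S)-5-(4-hydroxy-3,5-dimethoxyphenyl)-4-{[(4-hydroxy-3,5-dimethoxyphenyl)methoxy]methyl}oxolan-3-one F1. Ac2O/pyridine should convert it to the diacetate ketone F2. Irradiation as in step 10 should give 8-hydroxysyringaresinol diacetate F3, and K2CO3 in methanol should remove the aryl acetates to give 18.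

Step 6 (anti-aldol). Under triethylamine at room temperature the magnesium enolate may expel the arylmethoxide by β-elimination, and slow addition to the electron-rich aldehyde may erode conversion and anti selectivity. The fallback sets out from 11 and 3 and comes back at 16; it fixes only C7' kinetically and sets C8' by equilibration. The boron-mediated syn-aldol (Bu2BOTf, iPr2NEt, CH2Cl2, −78 to 0 °C) with the same auxiliary should give the syn adduct (S)-4-benzyl-3-[(2S,3S)-3-Ar-3-hydroxy-2-{[(Ar)methoxy]methyl}propanoyl]oxazolidin-2-one F4, in which C7' has the required configuration. The chemistry of steps 7 to 9 should then give the syn Weinreb amide F5, the (3S,4S) chloromethyl ketone F6 and the cis ketone (4S,5S)-5-Ar-4-{[(Ar)methoxy]methyl}oxolan-3-one F7. Epimerisation at C8' next to the ketone (catalytic DBU, CH2Cl2, 0 °C, if the carbonate of the ring closure has not already done it) should convert F7 to the more stable trans ketone 16.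

Step 9 (ring-A closure). Under carbonate the β-hydroxy ketone may fragment by retro-aldol reaction, or the arm may be lost by β-elimination, before the ether forms. The fallback sets out from 13 and comes back at 16; it closes ring A under neutral conditions by carbenoid O–H insertion. Silylation (TESOTf, 2,6-lutidine, CH2Cl2, −78 °C) should give the triethylsilyl ether of the aldol adduct F8, and LiOH/H2O2 (THF/H2O, 0 °C) should give the (2R,3S) silyloxy acid F9. Isobutyl chloroformate and N-methylmorpholine (THF, −20 °C) should give the mixed isobutyl carbonic anhydride F10, which with diazomethane (Et2O, 0 °C) should give the silyloxy diazoketone F11. AcOH/THF/H2O at rt should free the hydroxyl to give the hydroxy diazoketone (3R,4S)-4-Ar-1-diazo-4-hydroxy-3-{[(Ar)methoxy]methyl}butan-2-one F12. Rh2(OAc)4 (1 mol %, CH2Cl2, rt) should then give 16 by intramolecular O–H insertion, which is expected to outrun ylide formation at O2.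

**Further compounds**

F1 | step 10 | (4R,5S)-5-(4-hydroxy-3,5-dimethoxyphenyl)-4-{[(4-hydroxy-3,5-dimethoxyphenyl)methoxy]methyl}oxolan-3-one | COc1cc([C@H]2OCC(=O)[C@@H]2COCc2cc(OC)c(O)c(OC)c2)cc(OC)c1O
F2 | step 10 | (4R,5S)-5-(4-acetoxy-3,5-dimethoxyphenyl)-4-{[(4-acetoxy-3,5-dimethoxyphenyl)methoxy]methyl}oxolan-3-one | COc1cc([C@H]2OCC(=O)[C@@H]2COCc2cc(OC)c(OC(C)=O)c(OC)c2)cc(OC)c1OC(C)=O
F3 | step 10 | 8-hydroxysyringaresinol 4,4'-diacetate | COc1cc([C@H]2OC[C@]3(O)[C@@H](c4cc(OC)c(OC(C)=O)c(OC)c4)OC[C@H]23)cc(OC)c1OC(C)=O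
F4 | step 6 | (S)-4-benzyl-3-[(2S,3S)-3-Ar-3-hydroxy-2-{[(Ar)methoxy]methyl}propanoyl]oxazolidin-2-one | O=C([C@@H](COCc1cc(OC)c(O[Si](C)(C)C(C)(C)C)c(OC)c1)[C@H](O)c1cc(OC)c(O[Si](C)(C)C(C)(C)C)c(OC)c1)N1[C@@H](Cc2ccccc2)COC1=O
F5 | step 6 | (2S,3S)-3-Ar-3-hydroxy-N-methoxy-N-methyl-2-{[(Ar)methoxy]methyl}propanamide | CON(C)C(=O)[C@@H](COCc1cc(OC)c(O[Si](C)(C)C(C)(C)C)c(OC)c1)[C@H](O)c1cc(OC)c(O[Si](C)(C)C(C)(C)C)c(OC)c1
F6 | step 6 | (3S,4S)-4-Ar-1-chloro-4-hydroxy-3-{[(Ar)methoxy]methyl}butan-2-one | ClCC(=O)[C@@H](COCc1cc(OC)c(O[Si](C)(C)C(C)(C)C)c(OC)c1)[C@H](O)c1cc(OC)c(O[Si](C)(C)C(C)(C)C)c(OC)c1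
F7 | step 6 | (4S,5S)-5-Ar-4-{[(Ar)methoxy]methyl}oxolan-3-one (cis) | COc1cc([C@H]2OCC(=O)[C@H]2COCc2cc(OC)c(O[Si](C)(C)C(C)(C)C)c(OC)c2)cc(OC)c1O[Si](C)(C)C(C)(C)C
F8 | step 9 | (S)-4-benzyl-3-[(2R,3S)-3-Ar-2-{[(Ar)methoxy]methyl}-3-(triethylsilyloxy)propanoyl]oxazolidin-2-one | O=C([C@H](COCc1cc(OC)c(O[Si](C)(C)C(C)(C)C)c(OC)c1)[C@H](O[Si](CC)(CC)CC)c1cc(OC)c(O[Si](C)(C)C(C)(C)C)c(OC)c1)N1[C@@H](Cc2ccccc2)COC1=O
F9 | step 9 | (2R,3S)-3-Ar-2-{[(Ar)methoxy]methyl}-3-(triethylsilyloxy)propanoic acid | OC(=O)[C@H](COCc1cc(OC)c(O[Si](C)(C)C(C)(C)C)c(OC)c1)[C@H](O[Si](CC)(CC)CC)c1cc(OC)c(O[Si](C)(C)C(C)(C)C)c(OC)c1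
F10 | step 9 | mixed isobutyl carbonic anhydride of F9 | CC(C)COC(=O)OC(=O)[C@H](COCc1cc(OC)c(O[Si](C)(C)C(C)(C)C)c(OC)c1)[C@H](O[Si](CC)(CC)CC)c1cc(OC)c(O[Si](C)(C)C(C)(C)C)c(OC)c1
F11 | step 9 | (3R,4S)-4-Ar-1-diazo-3-{[(Ar)methoxy]methyl}-4-(triethylsilyloxy)butan-2-one | [N-]=[N+]=CC(=O)[C@H](COCc1cc(OC)c(O[Si](C)(C)C(C)(C)C)c(OC)c1)[C@H](O[Si](CC)(CC)CC)c1cc(OC)c(O[Si](C)(C)C(C)(C)C)c(OC)c1
F12 | step 9 | (3R,4S)-4-Ar-1-diazo-4-hydroxy-3-{[(Ar)methoxy]methyl}butan-2-one | [N-]=[N+]=CC(=O)[C@H](COCc1cc(OC)c(O[Si](C)(C)C(C)(C)C)c(OC)c1)[C@H](O)c1cc(OC)c(O[Si](C)(C)C(C)(C)C)c(OC)c1
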